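**Assumptions.** The target has no stereocentre (the bridging carbon is a CH2), so it is achiral and no stereocontrol is needed. The two acyl chlorides are numbered as starting materials; other atom-donating reagents are given on the "Reagents that add atoms" line. The route is a paper design based on known reaction types and has not been run.

**Retrosynthetic overview**
- The target is an unsymmetrical methylene-bis(acylphloroglucinol). The ArCH2–Ar' bond is cut on the side of the trihydroxy-valeryl ring: Michael addition of 2,4,6-trihydroxy-3-methylvalerophenone to the o-quinone methide of the butyryl ring.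
- The o-quinone methide comes from the Mannich base of aspidinol (2,6-dihydroxy-4-methoxy-3-methylbutyrophenone), so the other C–CH2 bond is made by a Mannich aminomethylation.
- Both monomers come from 2,4,6-trimethoxytoluene by Friedel–Crafts acylation, followed by chelation-controlled bis-ortho-demethylation (aspidinol) or exhaustive demethylation (the triol).
- 2,4,6-Trimethoxytoluene comes from 1,3,5-trimethoxybenzene by lithiation and methylation.
- No ring is built: both benzene rings derive from 1,3,5-trimethoxybenzene, with the butyryl ring elaborated first.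

**Route**

Step 1
Reactants: 1 1,3,5-trimethoxybenzene
Product: 3 2,4,6-trimethoxytoluene (1,3,5-trimethoxy-2-methylbenzene), via 2,4,6-trimethoxyphenyllithium 2 (not isolated)
Conditions: n-BuLi (1.1 equiv), TMEDA (1.1 equiv), THF, 0 °C → rt, 1 h; then MeI (1.5 equiv), 0 °C → rt
Reagents that add atoms: iodomethane, CI
Why: Directed ortho-lithiation at a C–H flanked by two methoxy groups (all three such positions are equivalent), then SN2 methylation of the aryllithium; no stereocentre.

Step 2
Reactants: 3 2,4,6-trimethoxytoluene; 4 butanoyl chloride
Product: 5 1-(2,4,6-trimethoxy-3-methylphenyl)butan-1-one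
Conditions: AlCl3 (1.2 equiv), CH2Cl2, −10 → 0 °C, 2 h; ice/1 M HCl
Reagents that add atoms: none
Why: Friedel–Crafts acylation at one of the two equivalent free positions of the electron-rich ring; the ketone deactivates the ring against a second acylation and the low temperature limits ether cleavage.

Step 3
Reactants: 5 1-(2,4,6-trimethoxy-3-methylphenyl)butan-1-one
Product: 6 aspidinol, 1-(2,6-dihydroxy-4-methoxy-3-methylphenyl)butan-1-one
Conditions: AlCl3 (4 equiv), CH2Cl2, 0 → 40 °C, 12–16 h; ice-water
Reagents that add atoms: none
Why: Chelation-controlled Lewis-acid ether cleavage: aluminium bound to the ketone oxygen activates each flanking ortho-methoxy group through a six-membered chelate for chloride attack on methyl, while the para 4-OMe cannot chelate and is kept.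

Step 4
Reactants: 3 2,4,6-trimethoxytoluene; 7 pentanoyl chloride
Product: 8 1-(2,4,6-trimethoxy-3-methylphenyl)pentan-1-one
Conditions: AlCl3 (1.2 equiv), CH2Cl2, −10 → 0 °C, 2 h; ice/1 M HCl
Reagents that add atoms: none
Why: Friedel–Crafts acylation, as in step 2, at the only type of free ring position.

Step 5
Reactants: 8 1-(2,4,6-trimethoxy-3-methylphenyl)pentan-1-one
Product: 9 1-(2,4,6-trihydroxy-3-methylphenyl)pentan-1-one
Conditions: BBr3 (5 equiv), CH2Cl2, −78 °C → rt, 16 h; ice-water
Reagents that add atoms: none
Why: Exhaustive BBr3 cleavage of the three aryl methyl ethers (adduct formation, then SN2 attack of bromide on methyl); the aryl ketone and alkyl chain are inert, and hydrolysis of the borates releases the triol.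

Step 6
Reactants: 6 aspidinol
Product: 10 1-{3-[(dimethylamino)methyl]-2,6-dihydroxy-4-methoxy-5-methylphenyl}butan-1-one
Conditions: Eschenmoser's salt (1.1 equiv), MeCN, 0 °C → rt, 2 h, Ar; sat. aq NaHCO3 to pH 7–8, EtOAc extraction; used without chromatography
Reagents that add atoms: N,N-dimethylmethyleneiminium iodide (Eschenmoser's salt), C=[N+](C)C.[I-]
Why: Mannich reaction with the preformed iminium salt at the only unsubstituted ring carbon of 6, which is ortho/para to three oxygen donors; the product forms as its HI salt, which prevents premature loss of amine.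

Step 7
Reactants: 10 1-{3-[(dimethylamino)methyl]-2,6-dihydroxy-4-methoxy-5-methylphenyl}butan-1-one; 9 1-(2,4,6-trihydroxy-3-methylphenyl)pentan-1-one (1.2 equiv)
Product: 12 1-[3-[(3-butanoyl-2,4-dihydroxy-6-methoxy-5-methylphenyl)methyl]-2,4,6-trihydroxy-5-methylphenyl]pentan-1-one (target CNP0210501.0), via o-quinone methide 11 (not isolated)
Conditions: 1,4-dioxane, 100 °C, slow Ar sweep, 3 h; 1 M HCl wash, chromatography/crystallisation
Reagents that add atoms: none
Why: On heating, the ortho-hydroxybenzylamine loses Me2NH to give o-quinone methide 11, an exocyclic enone that is captured by intermolecular Michael addition of the only free ring carbon of the vinylogous acid 9; tautomerisation restores both aromatic rings and the new CH2 bridge is not stereogenic.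

**Compound list**
1 | 1,3,5-trimethoxybenzene | COc1cc(OC)cc(OC)c1 | starting material
2 | 2,4,6-trimethoxyphenyllithium | [Li]c1c(OC)cc(OC)cc1OC | intermediate
3 | 2,4,6-trimethoxytoluene (1,3,5-trimethoxy-2-methylbenzene) | Cc1c(OC)cc(OC)cc1OC | intermediate
4 | butanoyl chloride | CCCC(Cl)=O | starting material
5 | 1-(2,4,6-trimethoxy-3-methylphenyl)butan-1-one | CCCC(=O)c1c(OC)cc(OC)c(C)c1OC | intermediate
6 | aspidinol, 1-(2,6-dihydroxy-4-methoxy-3-methylphenyl)butan-1-one | CCCC(=O)c1c(O)cc(OC)c(C)c1O | intermediate
7 | pentanoyl chloride | CCCCC(Cl)=O | starting material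
8 | 1-(2,4,6-trimethoxy-3-methylphenyl)pentan-1-one | CCCCC(=O)c1c(OC)cc(OC)c(C)c1OC | intermediate
9 | 1-(2,4,6-trihydroxy-3-methylphenyl)pentan-1-one | CCCCC(=O)c1c(O)cc(O)c(C)c1O | intermediate
10 | 1-{3-[(dimethylamino)methyl]-2,6-dihydroxy-4-methoxy-5-methylphenyl}butan-1-one | CCCC(=O)c1c(O)c(CN(C)C)c(OC)c(C)c1O | intermediate
11 | o-quinone methide, 2-butanoyl-3-hydroxy-5-methoxy-4-methyl-6-methylidenecyclohexa-2,4-dien-1-one | C=C1C(=O)C(C(=O)CCC)=C(O)C(C)=C1OC | intermediate
12 | 1-[3-[(3-butanoyl-2,4-dihydroxy-6-methoxy-5-methylphenyl)methyl]-2,4,6-trihydroxy-5-methylphenyl]pentan-1-one | CCCCC(=O)c1c(O)c(C)c(O)c(Cc2c(O)c(C(=O)CCC)c(O)c(C)c2OC)c1O | target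

**Totals**
Total step count: 7. Longest linear sequence: 5 steps (1 → 3 → 5 → 6 → 10 → 12, i.e. steps 1, 2, 3, 6, 7).

**Three steps most likely to fail**

Step 7 (fragment union). The risk is slow capture of the quinone methide or amine-promoted methylene exchange that gives the two symmetrical dimers. The fallback swaps the roles of the two rings and sets out from 9. Compound 9 is aminomethylated with Eschenmoser's salt (MeCN, 0 °C → rt, NaHCO3 work-up) to 1-{3-[(dimethylamino)methyl]-2,4,6-trihydroxy-5-methylphenyl}pentan-1-one F3. F3 is heated with aspidinol 6 in dioxane at 100 °C, so that it loses dimethylamine to the more readily formed 3,5-dihydroxy-4-methyl-6-methylidene-2-pentanoylcyclohexa-2,4-dien-1-one F4. The free ring carbon of 6 adds to F4 in a Michael reaction, and the route is rejoined at 12.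

Step 3 (bis-ortho-demethylation). The risk is that the reaction stops at the mono-phenol or also cleaves the 4-OMe. The fallback sets out from 5 and sets the ether pattern by alkylation instead of dealkylation. All three ethers of 5 are removed with BBr3 (CH2Cl2, −78 °C → rt) to give 1-(2,4,6-trihydroxy-3-methylphenyl)butan-1-one F1. F1 is then mono-O-methylated with Me2SO4 (1.0 equiv) and K2CO3 (1.0 equiv) in acetone at rt. The 4-OH, para to the acyl group, not hydrogen-bonded to the carbonyl and the most acidic, should react first; the minor 6-O-methyl isomer and the dimethyl ether are removed by chromatography. The route is rejoined at 6.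

Step 5 (exhaustive demethylation of the ketone). The risk is incomplete cleavage of the 4-OMe or degradation of the electron-rich ketone on long exposure to BBr3. The fallback sets out from 3 and reverses the order of events. Compound 3 is demethylated first with BBr3 (CH2Cl2, −78 °C → rt) to 2-methylbenzene-1,3,5-triol F2, which carries no sensitive ketone. F2 is then C-acylated with pentanoyl chloride 7 under AlCl3 in nitrobenzene/CH2Cl2 (rt → 50 °C, Friedel–Crafts acylation of the free phenol). The route is rejoined at 9.

**Further compounds**
F1 | step 3 | 1-(2,4,6-trihydroxy-3-methylphenyl)butan-1-one | CCCC(=O)c1c(O)cc(O)c(C)c1O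
F2 | step 5 | 2-methylbenzene-1,3,5-triol (2-methylphloroglucinol) | Cc1c(O)cc(O)cc1O
F3 | step 7 | 1-{3-[(dimethylamino)methyl]-2,4,6-trihydroxy-5-methylphenyl}pentan-1-one | CCCCC(=O)c1c(O)c(C)c(O)c(CN(C)C)c1O
F4 | step 7 | 3,5-dihydroxy-4-methyl-6-methylidene-2-pentanoylcyclohexa-2,4-dien-1-one | C=C1C(=O)C(C(=O)CCCC)=C(O)C(C)=C1O
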